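## Structural features

The target is a germacranolide: a ten-membered carbocycle (C1–C10) trans-fused through C6–C7 to an α-methylene-γ-butyrolactone (C11, C12, C13; lactone oxygen on C6). The ring carries a Z trisubstituted alkene C4=C5 (methyl C15), a trans 1β,10α-epoxide across C1–C10 (methyl C14) that derives from an E alkene, a benzoate on C3 (S), and on C8 (R) the ester of (2R,3S)-2,3-dimethyloxirane-2-carboxylic acid, whose two methyl groups are cis (tiglate series). C6, C7 and C8 are contiguous, with O6 anti and O8 syn to the C7–C11 bond; C3 is an isolated allylic centre next to C4, and C1/C10 are set together. Fragile groups are the exo-methylene lactone (a Michael acceptor for phosphines, amines and alkoxides), the two epoxides, the allylic benzoate and, before the last step, the cyclodeca-1(10),4-diene, which can cyclise across the ring under acid and undergo Cope rearrangement on heating. The real difficulty is the ten-membered ring with one E and one Z trisubstituted alkene in a 1,5-relationship, together with the O6/C11/O8 triad on a flexible ring. The key step exploits exactly this 1,5-diene: C10=C1–C2–C3–C4=C5, closed through C6–C9, is what a bicyclo[2.2.0]hexane (C10, C1, C2, C3, C4, C5) gives on cycloreversion, and that bicycle results from adding the C5=C10 bond of a 3-methylcyclohexenone (C5–C10, carbonyl at C6) across the C1=C4 bond of a methylcyclobutene (C1–C4). Two points of structure decide the design of the partners. O3 sits on the carbon next to the methyl-bearing C4, so the cyclobutene must be a 2-methylcyclobut-2-en-1-ol derivative (a 3-methyl isomer would put the oxygen on C2). An acetate arm introduced at C7 next to an existing C8 oxygen enters anti to it, so the ring is built with O8 α and C8 is inverted when the ester is made.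

## Logic of the disconnections

32 to 31. The two C–O bonds of the ring epoxide are cut. The oxide is the most acid-sensitive group and C1=C10 is the only electron-rich alkene of 31, so it is made last. This asks for a peracid that attacks only C1=C10 and only its outer face.

31 to 27 and 30. The C8–O bond is cut, not the acyl–oxygen bond, so that O8 arrives with the acid and with inversion at C8. The reason is that the C7 arm can only be placed anti to a C8 oxygen already present, whereas the target has them syn. The gain is a convergent union with a separately made chiral acid. The demand is a clean SN2 displacement at a hindered ring carbinol in the presence of the exo-methylene lactone.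

30 to 29 to 28. The acid is taken back to the primary alcohol and then to the alkene by removing the oxirane oxygen. The E geometry of 28 fixes the cis relation of the methyl groups, and a tartrate-controlled epoxidation has to fix the absolute sense.

27 to 26 to 25 to 24. The benzoate C–O bond and the two Si–O bonds are cut in an order that acylates O3 before O8 is released. This lets the epoxy ester enter at the latest possible point. It demands that the triethylsilyl ether on O3 be removed without touching the tert-butyldimethylsilyl ether on O8.

24 to 21. The C11=C13 bond is cut. The exo-methylene group is introduced only after all other C–C bonds exist and while both hydroxyls are silyl ethers, so that the only enolisable position is C11.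

21 to 19. The lactone C12–O6 bond is cut and C6 is returned to the ketone level. The ketone is what the photochemistry needs and what steers the ring opening. The forward step must deliver hydride so that O6 ends anti to the arm.

19 to 18. The bonds C1–C4 and C5–C10 are re-formed, which turns the ten-membered dienone into a 6-4-4 tricycle. The medium ring and both trisubstituted alkenes disappear from the problem. The forward thermolysis must give E at C1=C10, Z at C4=C5, and stop before a Cope rearrangement.

18 to 9 and 17. The bonds C10–C1 and C5–C4 are cut (key step). The gain is two monocyclic fragments of ten and five carbons that carry C7/C8 and C3 respectively. The demand is head-to-tail orientation of the two methyl-bearing carbons.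

9 to 7 and 8. The C7–C11 bond is cut. Alkylation of the α′ enolate sets C7 anti to O8. The enolate must be alkylated before it can expel the β-silyloxy group.

7 to 6 to 5. The C10–C14 bond is cut with a 1,3-transposition of the carbonyl. This allows the methyl to enter by simple 1,2-addition and puts the carbonyl on C6.

5 to 3 to 2 to 1. The enone is traced to an all-cis 1,3,5-trioxygenated cyclohexane whose three carbinol carbons become C6, C8 and C10. One enzymatic acylation of the meso diol 2 supplies the absolute configuration of C8.

17 to 16 to 15 to 13 to 10 and 11. The Si–O bond, then the C3–H bond (asymmetric reduction), then a carbonyl transposition lead to 13. Compound 13 is cut across the ring into 10 and 11, a union that places the methyl next to the carbonyl, as C4/C3 of the target require.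

## Other disconnections considered

Alternative 1: The cut is C9–C10 of the ring. In the forward sense the 1-alkoxyvinyl group on C7 of the seco-lactone A1 is hydroborated with 9-BBN (boron to C9, hydrogen to C8), and the alkylborane is coupled with the E alkenyl iodide under PdCl2(dppf) and base to give the ten-membered lactone A2. In its favour, both trisubstituted alkenes are fixed in open-chain form before the ring exists, so their geometry is not in doubt; on this point it is better than the chosen plan. The lactone with C6 and C7 is also in place before cyclisation. Against it: closing a ten-membered ring by sp3–sp2 coupling must overcome transannular strain at high dilution; the borane carries an alkoxy group on the neighbouring carbon and can lose it by β-elimination; and C8 is set by hydroboration of an enol ether under substrate control only. The chosen plan makes the medium ring by opening fused small rings, with no entropic penalty, but leaves alkene geometry to a thermal process. A1 would need a long linear assembly, so step economy is unlikely to be better.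

Alternative 2: The cuts are C7–C11 and C8–O. A bromoacetal on O6 of the cyclodecatrienol derivative A3 gives a C11 radical that adds 5-exo to C7, and the C8 radical is captured by TEMPO to give the lactol ether A4. In its favour, the C7–C11 bond and the C8 oxygen are installed in one step, and C7 is set from C6 through the new five-membered ring. On the O6/C11/O8 triad this is better than the chosen plan, which has to invert C8 late. Against it: the step does not build the ten-membered ring, so A3, a triene with three defined alkenes, must come from elsewhere; the radicals can add across the ring to C4=C5 or C1=C10; and the face of the TEMPO capture at C8 rests on ring conformation. In mechanism it is equal in reliability to the photocycloaddition as a ring-forming event. In structure it solves a different problem from the chosen plan, and in step count it adds N–O cleavage and lactol oxidation after the key step.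

Alternative 3: The cut is C3–C8, which turns the ten-membered ring into the cis-fused bicyclo[4.4.0]decadiene diol A5. Lead tetraacetate cleaves the ring-fusion glycol and gives the cyclodecadienedione A6. In its favour, glycol cleavage is a very dependable two-electron fragmentation, the ring expansion has no entropic cost, and the chiral pool supplies C7; in reliability of the ring-forming event it is equal to or better than the photochemical–thermal pair. Against it: both alkenes come from six-membered rings and are therefore Z, whereas the target needs E at C1=C10, and a non-conjugated ring alkene cannot simply be isomerised. In addition, C3 and C8 arrive as ketones that need two stereoselective reductions on the medium ring, the β,γ-unsaturated diketone can isomerise or close across the ring, and the lactone must still be made by oxidation of the allylic side chain. The chosen plan delivers the E/Z pattern and the C3 and C8 oxygens at the right oxidation level, at the price of a C8 inversion.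

Key step: step 11

Assumption: the lipase acylates the hydroxyl of 2 that leads to 3 as drawn; if the enzyme prefers the other hydroxyl, 3 is obtained instead by its hydrolysis of the meso diacetate of 2.

Remark: from step 11 on, ring positions carry germacrane numbers (C1–C15), and α/β are used as for germacranolides with H-7 α. Compound 18 is drawn as the facial isomer expected to predominate; every cis-anti-cis facial isomer leads to the same 19.

## Route

Step 1
Reactants: 1 cis,cis-cyclohexane-1,3,5-triol
Product: 2 (1R,3S,5s)-5-[(tert-butyldimethylsilyl)oxy]cyclohexane-1,3-diol (all-cis, meso)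
Conditions: TBSCl (1.0 equiv), imidazole, DMF, 0 °C → rt
Reagents that add atoms: tert-butyldimethylsilyl chloride, CC(C)(C)[Si](C)(C)Cl
Why: Corey silylation of one of three equivalent hydroxyls; the reaction is statistical, and unreacted 1 and over-silylated material are recycled. No stereocentre is created, since 2 is meso.

Step 2
Reactants: 2 (1R,3S,5s)-5-[(tert-butyldimethylsilyl)oxy]cyclohexane-1,3-diol
Product: 3 (1R,3S,5S)-3-[(tert-butyldimethylsilyl)oxy]-5-hydroxycyclohexyl acetate (all-cis)
Conditions: Pseudomonas cepacia lipase (Amano PS), vinyl acetate, t-BuOMe, 30 °C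
Reagents that add atoms: vinyl acetate, CC(=O)OC=C
Why: Lipase-catalysed transesterification of a meso diol acylates one of the two enantiotopic hydroxyls; this single event fixes the absolute configuration of the silyloxy carbon that becomes C8.

Step 3
Reactants: 3 (1R,3S,5S)-3-[(tert-butyldimethylsilyl)oxy]-5-hydroxycyclohexyl acetate
Product: 5 (R)-5-[(tert-butyldimethylsilyl)oxy]cyclohex-2-en-1-one, via β-acetoxy ketone 4 (not isolated)
Conditions: Dess–Martin periodinane, CH2Cl2, 0 °C → rt; then Et3N, 0 °C
Reagents that add atoms: none
Why: Dess–Martin oxidation gives the β-acetoxy ketone, which loses acetic acid by E1cB when the amine is added. Acetate is much the better leaving group, so the silyloxy group on the other β carbon should stay.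

Step 4
Reactants: 5 (R)-5-[(tert-butyldimethylsilyl)oxy]cyclohex-2-en-1-one
Product: 6 (5R)-5-[(tert-butyldimethylsilyl)oxy]-1-methylcyclohex-2-en-1-ol (both C1 epimers)
Conditions: MeLi, CeCl3, THF, −78 °C
Reagents that add atoms: methyllithium, [Li]C
Why: 1,2-Addition of the organocerium reagent to the enone; CeCl3 suppresses enolisation and β-elimination. The configuration of the new carbinol is irrelevant because it is removed in step 5.

Step 5
Reactants: 6 (5R)-5-[(tert-butyldimethylsilyl)oxy]-1-methylcyclohex-2-en-1-ol
Product: 7 (S)-5-[(tert-butyldimethylsilyl)oxy]-3-methylcyclohex-2-en-1-one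
Conditions: [C5H5NH][CrO3Cl] (pyridinium chlorochromate), 4 Å MS, CH2Cl2, rt
Reagents that add atoms: none
Why: Babler–Dauben oxidative transposition: the tertiary allylic chromate ester undergoes a [3,3] shift and the resulting secondary chromate is oxidised to the β-methyl enone. The silyloxy carbon is untouched; its descriptor changes from R to S only through the priority rules.

Step 6
Reactants: 7 (S)-5-[(tert-butyldimethylsilyl)oxy]-3-methylcyclohex-2-en-1-one; 8 methyl bromoacetate
Product: 9 methyl 2-[(1R,6S)-6-[(tert-butyldimethylsilyl)oxy]-4-methyl-2-oxocyclohex-3-en-1-yl]acetate (fragment 1; arm and silyloxy group trans)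
Conditions: LiN(iPr)2, THF, −78 °C; then 8, DMPU, −78 → −40 °C
Reagents that add atoms: none
Why: Kinetic deprotonation at the α′ carbon gives the cross-conjugated lithium dienolate, which is alkylated anti to the adjacent silyloxy group, as in α′-alkylation of 5-substituted cyclohexenones of the carvone type. This sets C7 (R) trans to O8. Low temperature and a reactive electrophile keep the β-silyloxy enolate from eliminating.

Step 7
Reactants: 10 1-ethoxyprop-1-yne; 11 acetyl chloride
Product: 13 3-ethoxy-2-methylcyclobut-2-en-1-one, via ketene 12 (not isolated)
Conditions: Et3N, Et2O, 0 °C → rt (11 added slowly)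
Reagents that add atoms: none
Why: Ketene generated in situ undergoes [2+2] cycloaddition with the electron-rich ynol ether. The methyl-bearing alkyne carbon bonds to the ketene carbonyl carbon, which places the methyl on C2 next to the carbonyl.

Step 8
Reactants: 13 3-ethoxy-2-methylcyclobut-2-en-1-one
Product: 15 2-methylcyclobut-2-en-1-one, via cyclobutenol 14 (not isolated)
Conditions: i-Bu2AlH, CH2Cl2, −78 °C; then 1 M HCl, 0 °C
Reagents that add atoms: none
Why: Stork–Danheiser reduction–hydrolysis: 1,2-reduction of the vinylogous ester, then acid hydrolysis of the enol ether with allylic transposition, gives the enone with the methyl on the α carbon. The volatile, sensitive enone is kept in solution and used at once.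

Step 9
Reactants: 15 2-methylcyclobut-2-en-1-one
Product: 16 (S)-2-methylcyclobut-2-en-1-ol
Conditions: (R)-2-methyl-CBS-oxazaborolidine (15 mol %), catecholborane, toluene/CH2Cl2, −78 °C
Reagents that add atoms: none
Why: Corey–Bakshi–Shibata reduction: the carbonyl binds with the larger 2-methylalkenyl arm away from the catalyst, so hydride is delivered to one face; with the (R) catalyst this should give the (S) carbinol, the future C3. Catecholborane at low temperature avoids hydroboration of the strained alkene.

Step 10
Reactants: 16 (S)-2-methylcyclobut-2-en-1-ol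
Product: 17 (S)-triethyl[(2-methylcyclobut-2-en-1-yl)oxy]silane (fragment 2)
Conditions: Et3SiCl, imidazole, CH2Cl2, 0 °C
Reagents that add atoms: chlorotriethylsilane, CC[Si](Cl)(CC)CC
Why: Standard silylation of a secondary allylic alcohol; the stereocentre is not touched. The triethylsilyl group is chosen so that O3 can later be released before O8.

Step 11
Reactants: 9 methyl 2-[(1R,6S)-6-[(tert-butyldimethylsilyl)oxy]-4-methyl-2-oxocyclohex-3-en-1-yl]acetate; 17 (S)-triethyl[(2-methylcyclobut-2-en-1-yl)oxy]silane
Product: 18 cis-anti-cis 6-4-4 tricyclic ketone: six-membered ring C5–C10 (C6 ketone, C7 acetate arm, C8 tert-butyldimethylsilyloxy, C10 methyl), central cyclobutane C10–C1–C4–C5, outer cyclobutane C1–C2–C3–C4 (C3 triethylsilyloxy, C4 methyl); 3S, 7R, 8S; new bonds anti to O8 and anti to O3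
Conditions: hν (350 nm, Pyrex), 17 (3 equiv), CH2Cl2, degassed, −20 °C
Reagents that add atoms: none
Why: Irradiation at 350 nm excites only the enone (n→π*), which crosses to its twisted triplet; this is the enone–alkene [2+2] photocycloaddition of the de Mayo/Corey type, in its known variant with a cyclobutene as the alkene. The triplet bonds first from its β carbon C10 to the unsubstituted cyclobutene carbon C1, giving a 1,4-biradical with a tertiary centre at C4 and an α-acyl centre at C5, and after spin inversion C4–C5 closes; the new cyclobutane (C10–C1–C4–C5) is thus formed stepwise by biradical recombination. The required orientation (C10–C1, C5–C4) is secured by the two methyl groups: the alternative would join the two fully substituted carbons C10 and C4 and pass through a secondary radical at C1. C1 and C4 are necessarily cis because both bonds are made to one face of the four-membered ring. C5 and C10 end cis because a trans-fused bicyclo[4.2.0]octanone that carries a further fused four-membered ring is too strained, and the planar C5 radical closes on the face that gives the cis fusion. The two outer rings lie anti across the new ring because the cyclobutene approaches with its CH2–CH(OSi) edge turned away from the six-membered ring. Facial choice (anti to the C8 silyloxy group on the enone, anti to the C3 silyloxy group on the cyclobutene, as drawn) is not required, since C1, C4, C5 and C10 all become sp2 in step 12. The excess of 17 suppresses enone dimerisation and is recovered.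

Step 12
Reactants: 18 cis-anti-cis 6-4-4 tricyclic ketone
Product: 19 methyl (1(10)E,4Z)-8α-(tert-butyldimethylsilyloxy)-6-oxo-3β-(triethylsilyloxy)-13-norgermacra-1(10),4-dien-12-oate, that is methyl 2-[(1R,3Z,5S,7E,10S)-10-[(tert-butyldimethylsilyl)oxy]-4,8-dimethyl-2-oxo-5-[(triethylsilyl)oxy]cyclodeca-3,7-dien-1-yl]acetate
Conditions: toluene (0.01 M), BHT, base-washed sealed tube, 200 °C
Reagents that add atoms: none
Why: Thermal cycloreversion of the bicyclo[2.2.0]hexane: homolysis of C5–C10 (tertiary radical and α-keto radical) followed by cleavage of C1–C4 releases the strain of both four-membered rings. C9 and C2 are anti across C10–C1 in the cis-anti-cis tricycle, which translates into E at C1=C10, while rotation at the stabilised C5 radical lets the conjugated C4=C5 form as the more stable Z enone. Conjugation of C4=C5 with the ketone should hold the product back from Cope rearrangement.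

Step 13
Reactants: 19 methyl (1(10)E,4Z)-8α-(tert-butyldimethylsilyloxy)-6-oxo-3β-(triethylsilyloxy)-13-norgermacra-1(10),4-dien-12-oate
Product: 21 (1(10)E,4Z)-8α-(tert-butyldimethylsilyloxy)-3β-(triethylsilyloxy)-13-norgermacra-1(10),4-dien-6α,12-olide (trans-fused lactone), via hydroxy ester 20 (not isolated)
Conditions: NaBH4, CeCl3·7H2O, MeOH, −78 → −30 °C; then DBU (cat.), toluene, 50 °C
Reagents that add atoms: none
Why: Luche 1,2-reduction of the enone. Hydride is expected to arrive on the outer face of the ring carbonyl and give the 6α-alcohol (O6 anti to the C7 arm), which closes the γ-lactone onto the methyl ester under the amidine base. The C6 configuration rests on substrate control and is treated as a risk below.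

Step 14
Reactants: 21 (1(10)E,4Z)-8α-(tert-butyldimethylsilyloxy)-3β-(triethylsilyloxy)-13-norgermacra-1(10),4-dien-6α,12-olide
Product: 24 (1(10)E,4Z)-8α-(tert-butyldimethylsilyloxy)-3β-(triethylsilyloxy)germacra-1(10),4,11(13)-trien-6α,12-olide, via Mannich base 22 (not isolated), via methiodide 23 (not isolated)
Conditions: LiN(iPr)2, THF, −78 °C; [CH2=NMe2]I, −78 °C → rt; MeI, MeOH, rt; NaHCO3 (aq), CH2Cl2, rt
Reagents that add atoms: N,N-dimethylmethyleneiminium iodide (Eschenmoser's salt), C=[N+](C)C.[I-]
Why: Mannich reaction of the lactone enolate at C11, the only enolisable position, then quaternisation and elimination of trimethylamine. The C11 stereocentre formed on the way is removed, and no ester is present that could be attacked by the enolate.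

Step 15
Reactants: 24 (1(10)E,4Z)-8α-(tert-butyldimethylsilyloxy)-3β-(triethylsilyloxy)germacra-1(10),4,11(13)-trien-6α,12-olide
Product: 25 (1(10)E,4Z)-8α-(tert-butyldimethylsilyloxy)-3β-hydroxygermacra-1(10),4,11(13)-trien-6α,12-olide
Conditions: PPTS, MeOH/CH2Cl2, 0 °C
Reagents that add atoms: none
Why: Mild acid-catalysed methanolysis removes the triethylsilyl ether and leaves the more hindered, less labile tert-butyldimethylsilyl ether; no stereocentre is touched.

Step 16
Reactants: 25 (1(10)E,4Z)-8α-(tert-butyldimethylsilyloxy)-3β-hydroxygermacra-1(10),4,11(13)-trien-6α,12-olide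
Product: 26 (1(10)E,4Z)-3β-benzoyloxy-8α-(tert-butyldimethylsilyloxy)germacra-1(10),4,11(13)-trien-6α,12-olide
Conditions: BzCl, pyridine, DMAP (cat.), CH2Cl2, 0 °C → rt
Reagents that add atoms: benzoyl chloride, O=C(Cl)c1ccccc1
Why: Nucleophile-catalysed acylation of the allylic secondary alcohol with retention at C3.

Step 17
Reactants: 26 (1(10)E,4Z)-3β-benzoyloxy-8α-(tert-butyldimethylsilyloxy)germacra-1(10),4,11(13)-trien-6α,12-olide
Product: 27 (1(10)E,4Z)-3β-benzoyloxy-8α-hydroxygermacra-1(10),4,11(13)-trien-6α,12-olide
Conditions: HF·pyridine, pyridine, THF, 0 °C → rt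
Reagents that add atoms: none
Why: Fluoride-mediated desilylation under buffered conditions; the benzoate, the exo-methylene lactone and the diene should tolerate it.

Step 18
Reactants: 28 (E)-2-methylbut-2-en-1-ol
Product: 29 [(2S,3S)-2,3-dimethyloxiran-2-yl]methanol
Conditions: Ti(OiPr)4 (10 mol %), L-(+)-diethyl tartrate (12 mol %), t-BuOOH, 4 Å MS, CH2Cl2, −20 °C
Reagents that add atoms: tert-butyl hydroperoxide, CC(C)(C)OO
Why: Katsuki–Sharpless asymmetric epoxidation; with L-(+)-tartrate an E allylic alcohol gives the (2S,3S) epoxy alcohol, the same face as for (E)-hex-2-en-1-ol. The E geometry of 28 fixes the cis relation of the two methyl groups.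

Step 19
Reactants: 29 [(2S,3S)-2,3-dimethyloxiran-2-yl]methanol
Product: 30 (2R,3S)-2,3-dimethyloxirane-2-carboxylic acid
Conditions: TEMPO (cat.), PhI(OAc)2, MeCN/H2O, rt
Reagents that add atoms: water, O
Why: Oxoammonium oxidation of the primary alcohol through the aldehyde hydrate to the acid. The oxirane and both centres are untouched; C2 becomes R only through the priority rules.

Step 20
Reactants: 27 (1(10)E,4Z)-3β-benzoyloxy-8α-hydroxygermacra-1(10),4,11(13)-trien-6α,12-olide; 30 (2R,3S)-2,3-dimethyloxirane-2-carboxylic acid
Product: 31 (1(10)E,4Z)-3β-benzoyloxy-8β-[(2R,3S)-2,3-dimethyloxirane-2-carbonyloxy]germacra-1(10),4,11(13)-trien-6α,12-olide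
Conditions: PPh3, DIAD, toluene/THF, 0 °C → rt (betaine preformed)
Reagents that add atoms: none
Why: Mitsunobu esterification: the alkoxyphosphonium ion at C8 is displaced by the carboxylate with inversion, turning 8α-OH into the 8β ester, so that O8 ends syn to the C7–C11 bond. The glycidic acid is about as acidic as 4-nitrobenzoic acid, the acid of choice for hindered secondary alcohols. Preforming the betaine keeps free phosphine away from the exo-methylene lactone.

Step 21
Reactants: 31 (1(10)E,4Z)-3β-benzoyloxy-8β-[(2R,3S)-2,3-dimethyloxirane-2-carbonyloxy]germacra-1(10),4,11(13)-trien-6α,12-olide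
Product: 32 (4Z)-3β-benzoyloxy-1β,10α-epoxy-8β-[(2R,3S)-2,3-dimethyloxirane-2-carbonyloxy]germacra-4,11(13)-dien-6α,12-olide (1R,3S,6R,7R,8R,10R; the target)
Conditions: mCPBA, NaHCO3, CH2Cl2, 0 °C
Reagents that add atoms: 3-chloroperoxybenzoic acid, OOC(=O)c1cccc(Cl)c1
Why: Prilezhaev epoxidation: C1=C10 is the only electron-rich alkene (C4=C5 is flanked by two allylic acyloxy groups, C11=C13 is conjugated). Attack on the outer face of the E alkene should give the 1β,10α oxide (1R,10R), the sense usual for peracid epoxidation of germacranolide 1(10)-alkenes.

## Compound list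

1 | cis,cis-cyclohexane-1,3,5-triol (all-cis) | O[C@@H]1C[C@H](O)C[C@H](O)C1 | starting material
2 | (1R,3S,5s)-5-[(tert-butyldimethylsilyl)oxy]cyclohexane-1,3-diol (all-cis, meso) | O[C@@H]1C[C@H](O)C[C@H](O[Si](C)(C)C(C)(C)C)C1 | intermediate
3 | (1R,3S,5S)-3-[(tert-butyldimethylsilyl)oxy]-5-hydroxycyclohexyl acetate (all-cis) | O[C@H]1C[C@@H](OC(C)=O)C[C@@H](O[Si](C)(C)C(C)(C)C)C1 | intermediate
4 | (1S,3R)-3-[(tert-butyldimethylsilyl)oxy]-5-oxocyclohexyl acetate | O=C1C[C@@H](OC(C)=O)C[C@@H](O[Si](C)(C)C(C)(C)C)C1 | intermediate
5 | (R)-5-[(tert-butyldimethylsilyl)oxy]cyclohex-2-en-1-one | O=C1C=CC[C@@H](O[Si](C)(C)C(C)(C)C)C1 | intermediate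
6 | (5R)-5-[(tert-butyldimethylsilyl)oxy]-1-methylcyclohex-2-en-1-ol (both C1 epimers) | CC1(O)C=CC[C@@H](O[Si](C)(C)C(C)(C)C)C1 | intermediate
7 | (S)-5-[(tert-butyldimethylsilyl)oxy]-3-methylcyclohex-2-en-1-one | CC1=CC(=O)C[C@@H](O[Si](C)(C)C(C)(C)C)C1 | intermediate
8 | methyl bromoacetate | COC(=O)CBr | starting material
9 | methyl 2-[(1R,6S)-6-[(tert-butyldimethylsilyl)oxy]-4-methyl-2-oxocyclohex-3-en-1-yl]acetate (fragment 1, 7,8-trans) | CC1=CC(=O)[C@H](CC(=O)OC)[C@@H](O[Si](C)(C)C(C)(C)C)C1 | intermediate
10 | 1-ethoxyprop-1-yne | CCOC#CC | starting material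
11 | acetyl chloride | CC(=O)Cl | starting material
12 | ketene | C=C=O | intermediate
13 | 3-ethoxy-2-methylcyclobut-2-en-1-one | CCOC1=C(C)C(=O)C1 | intermediate
14 | 3-ethoxy-2-methylcyclobut-2-en-1-ol (racemic) | CCOC1=C(C)C(O)C1 | intermediate
15 | 2-methylcyclobut-2-en-1-one | CC1=CCC1=O | intermediate
16 | (S)-2-methylcyclobut-2-en-1-ol | CC1=CC[C@@H]1O | intermediate
17 | (S)-triethyl[(2-methylcyclobut-2-en-1-yl)oxy]silane (fragment 2) | CC1=CC[C@@H]1O[Si](CC)(CC)CC | intermediate
18 | cis-anti-cis 6-4-4 tricyclic ketone (C10–C1 and C5–C4 bonded; 3S,7R,8S; new bonds anti to O8 and O3) | O=C1[C@H](CC(=O)OC)[C@@H](O[Si](C)(C)C(C)(C)C)C[C@]2(C)[C@H]3C[C@H](O[Si](CC)(CC)CC)[C@@]3(C)[C@H]12 | intermediate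
19 | methyl (1(10)E,4Z)-8α-(tert-butyldimethylsilyloxy)-6-oxo-3β-(triethylsilyloxy)-13-norgermacra-1(10),4-dien-12-oate | O=C1/C=C(/C)[C@@H](O[Si](CC)(CC)CC)C/C=C(\C)C[C@H](O[Si](C)(C)C(C)(C)C)[C@H]1CC(=O)OC | intermediate
20 | methyl (1(10)E,4Z)-8α-(tert-butyldimethylsilyloxy)-6α-hydroxy-3β-(triethylsilyloxy)-13-norgermacra-1(10),4-dien-12-oate | O[C@@H]1/C=C(/C)[C@@H](O[Si](CC)(CC)CC)C/C=C(\C)C[C@H](O[Si](C)(C)C(C)(C)C)[C@H]1CC(=O)OC | intermediate
21 | (1(10)E,4Z)-8α-(tert-butyldimethylsilyloxy)-3β-(triethylsilyloxy)-13-norgermacra-1(10),4-dien-6α,12-olide | C1C(=O)O[C@@H]2/C=C(/C)[C@@H](O[Si](CC)(CC)CC)C/C=C(\C)C[C@H](O[Si](C)(C)C(C)(C)C)[C@@H]12 | intermediate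
22 | 11-(dimethylaminomethyl) derivative of 21 (C11 epimers) | CN(C)CC1C(=O)O[C@@H]2/C=C(/C)[C@@H](O[Si](CC)(CC)CC)C/C=C(\C)C[C@H](O[Si](C)(C)C(C)(C)C)[C@@H]12 | intermediate
23 | 11-(trimethylammoniomethyl) iodide of 21 (C11 epimers) | C[N+](C)(C)CC1C(=O)O[C@@H]2/C=C(/C)[C@@H](O[Si](CC)(CC)CC)C/C=C(\C)C[C@H](O[Si](C)(C)C(C)(C)C)[C@@H]12.[I-] | intermediate
24 | (1(10)E,4Z)-8α-(tert-butyldimethylsilyloxy)-3β-(triethylsilyloxy)germacra-1(10),4,11(13)-trien-6α,12-olide | C=C1C(=O)O[C@@H]2/C=C(/C)[C@@H](O[Si](CC)(CC)CC)C/C=C(\C)C[C@H](O[Si](C)(C)C(C)(C)C)[C@@H]12 | intermediate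
25 | (1(10)E,4Z)-8α-(tert-butyldimethylsilyloxy)-3β-hydroxygermacra-1(10),4,11(13)-trien-6α,12-olide | C=C1C(=O)O[C@@H]2/C=C(/C)[C@@H](O)C/C=C(\C)C[C@H](O[Si](C)(C)C(C)(C)C)[C@@H]12 | intermediate
26 | (1(10)E,4Z)-3β-benzoyloxy-8α-(tert-butyldimethylsilyloxy)germacra-1(10),4,11(13)-trien-6α,12-olide | C=C1C(=O)O[C@@H]2/C=C(/C)[C@@H](OC(=O)c3ccccc3)C/C=C(\C)C[C@H](O[Si](C)(C)C(C)(C)C)[C@@H]12 | intermediate
27 | (1(10)E,4Z)-3β-benzoyloxy-8α-hydroxygermacra-1(10),4,11(13)-trien-6α,12-olide | C=C1C(=O)O[C@@H]2/C=C(/C)[C@@H](OC(=O)c3ccccc3)C/C=C(\C)C[C@H](O)[C@@H]12 | intermediate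
28 | (E)-2-methylbut-2-en-1-ol | C/C=C(\C)CO | starting material
29 | [(2S,3S)-2,3-dimethyloxiran-2-yl]methanol | OC[C@]1(C)O[C@H]1C | intermediate
30 | (2R,3S)-2,3-dimethyloxirane-2-carboxylic acid | OC(=O)[C@]1(C)O[C@H]1C | intermediate
31 | (1(10)E,4Z)-3β-benzoyloxy-8β-[(2R,3S)-2,3-dimethyloxirane-2-carbonyloxy]germacra-1(10),4,11(13)-trien-6α,12-olide | C=C1C(=O)O[C@@H]2/C=C(/C)[C@@H](OC(=O)c3ccccc3)C/C=C(\C)C[C@@H](OC(=O)[C@]3(C)O[C@H]3C)[C@@H]12 | intermediate
32 | (4Z)-3β-benzoyloxy-1β,10α-epoxy-8β-[(2R,3S)-2,3-dimethyloxirane-2-carbonyloxy]germacra-4,11(13)-dien-6α,12-olide | C=C1C(=O)O[C@@H]2/C=C(/C)[C@@H](OC(=O)c3ccccc3)C[C@H]3O[C@]3(C)C[C@@H](OC(=O)[C@]3(C)O[C@H]3C)[C@@H]12 | target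

## Step count and least certain steps

Total: 21 steps. Longest linear sequence: 15 steps (steps 1–6, 11–17, 20, 21). Fragment 2 (steps 7–10) joins at step 11 and the acid (steps 18–19) at step 20.

Step 11 (key step). The likely failures are addition in the head-to-head sense, or slow addition with enone decomposition, because each new bond is made to a fully substituted carbon; syn or trans-fused adducts, which would open with other alkene geometries, could also form. Fallback: the photocycloaddition is run on the less hindered enone 7, the closest analogue of the known 3-methylcyclohexenone/cyclobutene pair, with 17. This gives the arm-less tricyclic ketone F1, with the same two bonds. F1 is then deprotonated at C7 with LiN(iPr)2 (C5 is a cyclobutane methine and is not competitive) and alkylated with 8 anti to O8. The fallback sets out from 7 and returns to the route at 18.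

Step 12. The opening may not stop at the diene: Cope rearrangement to a divinylcyclohexanone, formation of the E enone at C4=C5, or thermal loss of the β-silyloxy group next to the ketone are all possible at 200 °C. Inversion at C10–C1 instead of C4–C5 would be the most damaging outcome, since a Z alkene at C1=C10 cannot be corrected. Fallback: 18 is opened by flash vacuum pyrolysis with short contact time, accepting the kinetic geometry at the enone, and the (1(10)E,4E) isomer of 19 F2 is equilibrated to the Z enone in a separate step by reversible thiyl-radical addition (PhSSPh, hν). The fallback sets out from 18 and returns at 19.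

Step 13. Hydride may be delivered to the inner face of the C6 carbonyl, because the preferred conformation of the ten-membered dienone is not known. The 6β-alcohol would then close to the cis-fused lactone. Fallback: the 6β,12-cis-lactone F3 is saponified (LiOH, THF/H2O) and carefully acidified to the 6β-hydroxy acid F4, which is closed at once under Mitsunobu conditions (PPh3, DIAD, high dilution) with inversion at C6. The fallback sets out from 19 and returns at 21.

Step 20. The SN2 displacement at C8 may lose to elimination toward C9 or C7, or the hindered alkoxyphosphonium ion may not react; free phosphine could also add to the exo-methylene lactone. Fallback: 27 is oxidised with Dess–Martin periodinane to the 8-ketone F5 (kept cold, since the lactone oxygen is β to the new ketone). F5 is reduced under reagent control with a CBS oxazaborolidine and catecholborane to the 8β-alcohol F6, which is acylated with 30 by the Yamaguchi method (2,4,6-trichlorobenzoyl chloride, Et3N, DMAP). The fallback sets out from 27 and returns at 31.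

Step 6. The lithium enolate carries a silyloxy group on its β carbon and may expel it, which ends in aromatisation to a cresol; proton exchange to the extended dienolate and dialkylation are further risks. Fallback: 7 is converted without a free enolate (Me3SiOTf, Et3N) into the trimethylsilyl dienol ether F7. The α-ester radical from 8 is then added to C7 under visible-light photoredox catalysis with fac-Ir(ppy)3 (tris(2-phenylpyridinato)iridium); it adds anti to O8, and loss of the silyl group returns the ketone. The fallback sets out from 7 and returns at 9.

Step 21. The peracid may attack the inner face of C1=C10 and give the (1S,10S) oxide, or may also epoxidise C4=C5, since face selectivity rests on ring conformation alone. Fallback: reagent-controlled Shi epoxidation of 31 with the fructose-derived ketone enantiomer matched to the (1R,10R) oxide and KHSO5 (Oxone) under buffered conditions. The fallback sets out from 31 and returns at 32 and makes no new compound.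

## Further compounds

F1 | step 11 | arm-less cis-anti-cis tricyclic ketone (18 without the C7 acetate arm) | O=C1C[C@@H](O[Si](C)(C)C(C)(C)C)C[C@]2(C)[C@H]3C[C@H](O[Si](CC)(CC)CC)[C@@]3(C)[C@H]12
F2 | step 12 | (1(10)E,4E) isomer of 19 | O=C1/C=C(\C)[C@@H](O[Si](CC)(CC)CC)C/C=C(\C)C[C@H](O[Si](C)(C)C(C)(C)C)[C@H]1CC(=O)OC
F3 | step 13 | 6β,12-cis-lactone (C6 epimer of 21) | C1C(=O)O[C@H]2/C=C(/C)[C@@H](O[Si](CC)(CC)CC)C/C=C(\C)C[C@H](O[Si](C)(C)C(C)(C)C)[C@@H]12
F4 | step 13 | 6β-hydroxy acid | O[C@H]1/C=C(/C)[C@@H](O[Si](CC)(CC)CC)C/C=C(\C)C[C@H](O[Si](C)(C)C(C)(C)C)[C@H]1CC(=O)O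
F5 | step 20 | 8-ketone (3β-benzoyloxy-8-oxogermacra-1(10)E,4Z,11(13)-trien-6α,12-olide) | C=C1C(=O)O[C@@H]2/C=C(/C)[C@@H](OC(=O)c3ccccc3)C/C=C(\C)CC(=O)[C@@H]12
F6 | step 20 | 8β-alcohol (C8 epimer of 27) | C=C1C(=O)O[C@@H]2/C=C(/C)[C@@H](OC(=O)c3ccccc3)C/C=C(\C)C[C@@H](O)[C@@H]12
F7 | step 6 | trimethylsilyl dienol ether of 7 | CC1=CC(O[Si](C)(C)C)=C[C@@H](O[Si](C)(C)C(C)(C)C)C1
F0 | step 21 | none | none
A1 | alternative 1 | seco-lactone with 1-(4-methoxybenzyloxy)vinyl group on C7 and E alkenyl iodide at C10 | O=C1C[C@H](C(=C)OCc2ccc(OC)cc2)[C@H](O1)/C=C(/C)[C@@H](OC(=O)c1ccccc1)C/C=C(\C)I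
A2 | alternative 1 | ten-membered lactone with C3 benzoate and C8 4-methoxybenzyl ether | O=C1C[C@H]2[C@H](O1)/C=C(/C)[C@@H](OC(=O)c1ccccc1)C/C=C(\C)C[C@H]2OCc1ccc(OC)cc1
A3 | alternative 2 | 6-O-(2-bromo-1-ethoxyethyl) ether of the 3-silyloxycyclodeca-1(10),4,7-trien-6-ol (acetal carbon unassigned) | CCOC(CBr)O[C@@H]1/C=C(/C)[C@@H](O[Si](C)(C)C(C)(C)C)C/C=C(\C)C/C=C\1
A4 | alternative 2 | trans-fused lactol ethyl ether with C8 tetramethylpiperidinyloxy group | CCO[C@H]1C[C@H]2[C@H](O1)/C=C(/C)[C@@H](O[Si](C)(C)C(C)(C)C)C/C=C(\C)C[C@H]2ON1C(C)(C)CCCC1(C)C
A5 | alternative 3 | cis-fused bicyclo[4.4.0]decadiene with ring-fusion cis-diol (C3, C8), one diastereomer | C=C(CO[Si](C)(C)C(C)(C)C)[C@H]1[C@H](O[Si](C)(C)C(C)(C)C)C=C(C)[C@@]2(O)CC=C(C)C[C@@]12O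
A6 | alternative 3 | (1(10)Z,4Z)-cyclodecadiene-3,8-dione | C=C(CO[Si](C)(C)C(C)(C)C)[C@H]1[C@H](O[Si](C)(C)C(C)(C)C)/C=C(/C)C(=O)C/C=C(/C)CC1=O
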